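The isoflavone is cut through the two bonds that fuse the pyranone (ring C) to ring A, O1–C8a and C4–C4a, which sit on neighbouring ring-A carbons. An aryne spanning C4a–C8a is loaded in one operation by the enol of a formylated (2,4,5-trimethoxyphenyl)acetate: the enol oxygen arylates C8a and the resulting C4a anion acylates itself on the ester, closing ring C. The aryne comes from an ortho-silyl aryl triflate carrying 8-OMe, 7-OBn and a 5-tosylate as regiocontrol element. The enol already holds O1, C2, C3 (with ring B) and C4. Debenzylation, detosylation and a 7-O-(1,1-dimethylallyl) Claisen shift to C6, the only free position, finish the target.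

Key step: step 9

Remark: the 5-oxygen is carried as a tosylate and not a triflate, and enol 14 is used without prior deprotonation, so that the C4a anion of step 9 has no ready leaving group beside it and the released methoxide is neutralised by the enol proton.

Step 1
Reactants: 1 3-(benzyloxy)-4-methoxybenzaldehyde
Product: 3 3-(benzyloxy)-4-methoxyphenol, via aryl formate 2 (not isolated)
Conditions: mCPBA, CH2Cl2, rt; then K2CO3, MeOH, rt
Reagents that add atoms: mCPBA, O=C(OO)c1cccc(Cl)c1
Why: Dakin-type Baeyer–Villiger oxidation of the electron-rich aldehyde should give formate 2 by aryl migration, and mild methanolysis then releases the phenol.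

Step 2
Reactants: 3 3-(benzyloxy)-4-methoxyphenol
Product: 4 4-(benzyloxy)-2-hydroxy-5-methoxybenzaldehyde
Conditions: MgCl2, Et3N, (CH2O)n, MeCN, reflux; then 1 M HCl
Reagents that add atoms: paraformaldehyde (as formaldehyde), C=O
Why: Magnesium-phenoxide-directed ortho-formylation (Casnati–Skattebøl reaction) puts the formyl group only ortho to the hydroxyl, and of the two ortho sites the one not flanked by the benzyloxy group should be taken.

Step 3
Reactants: 4 4-(benzyloxy)-2-hydroxy-5-methoxybenzaldehyde
Product: 5 5-(benzyloxy)-2-formyl-4-methoxyphenyl 4-methylbenzenesulfonate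
Conditions: TsCl, Et3N, DMAP (cat.), CH2Cl2, 0 °C to rt
Reagents that add atoms: 4-toluenesulfonyl chloride, Cc1ccc(S(=O)(=O)Cl)cc1
Why: Routine O-sulfonylation of the phenol installs the group that later serves as sigma acceptor at C5 and keeps this oxygen distinct from the one created in step 4.

Step 4
Reactants: 5 5-(benzyloxy)-2-formyl-4-methoxyphenyl 4-methylbenzenesulfonate
Product: 7 5-(benzyloxy)-2-hydroxy-4-methoxyphenyl 4-methylbenzenesulfonate, via aryl formate 6 (not isolated)
Conditions: mCPBA, CH2Cl2, rt; then Et3N, MeOH, rt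
Reagents that add atoms: mCPBA, O=C(OO)c1cccc(Cl)c1
Why: A second Dakin-type Baeyer–Villiger oxidation, assisted by the para-benzyloxy group, turns the formyl carbon into the future triflate oxygen, and amine-catalysed methanolysis of formate 6 should spare the aryl tosylate, whose shift to the neighbouring oxygen would require a disfavoured endocyclic substitution at sulfur.

Step 5
Reactants: 7 5-(benzyloxy)-2-hydroxy-4-methoxyphenyl 4-methylbenzenesulfonate
Product: 8 5-(benzyloxy)-3-bromo-2-hydroxy-4-methoxyphenyl 4-methylbenzenesulfonate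
Conditions: NBS, CH2Cl2, −20 to 0 °C
Reagents that add atoms: N-bromosuccinimide, O=C1CCC(=O)N1Br
Why: Electrophilic aromatic bromination should take the only open position ortho to the free hydroxyl (its para position carries the benzyloxy group), the carbon between OH and OMe that becomes C8a.

Step 6
Reactants: 8 5-(benzyloxy)-3-bromo-2-hydroxy-4-methoxyphenyl 4-methylbenzenesulfonate
Product: 11 4-(benzyloxy)-3-methoxy-6-(tosyloxy)-2-(trimethylsilyl)phenyl trifluoromethanesulfonate, via aryl trimethylsilyl ether 9 (not isolated), via lithium 2-silylphenoxide 10 (not isolated)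
Conditions: HMDS, THF, 65 °C, then evaporation; n-BuLi, THF, −100 to −78 °C; Tf2O, −78 to 0 °C
Reagents that add atoms: hexamethyldisilazane, C[Si](C)(C)N[Si](C)(C)C; trifluoromethanesulfonic anhydride, O=S(=O)(OS(=O)(=O)C(F)(F)F)C(F)(F)F
Why: O-silylation, bromine–lithium exchange and 1,3 O-to-C silyl shift (retro-Brook rearrangement) place silicon on the brominated carbon and the freed phenoxide 10 is trapped as triflate, the standard one-pot entry to ortho-silylaryl triflates, with exchange at −100 °C expected to outpace attack of n-BuLi on the sulfonate.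

Step 7
Reactants: 12 2-(2,4,5-trimethoxyphenyl)acetic acid
Product: 13 methyl 2-(2,4,5-trimethoxyphenyl)acetate
Conditions: MeOH, H2SO4 (cat.), reflux
Reagents that add atoms: methanol, CO
Why: Fischer esterification in excess methanol should proceed cleanly on this unhindered arylacetic acid.

Step 8
Reactants: 13 methyl 2-(2,4,5-trimethoxyphenyl)acetate
Product: 14 methyl (Z)-3-hydroxy-2-(2,4,5-trimethoxyphenyl)acrylate
Conditions: NaH, HCO2Me, THF, 0 °C to rt; then 1 M HCl
Reagents that add atoms: methyl formate, COC=O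
Why: Crossed Claisen condensation of the ester enolate with methyl formate is driven by formation of the stabilised sodium enolate, and acidification should give the hydrogen-bonded Z enol, whose geometry equilibrates freely through the aldehyde tautomer.

Step 9
Reactants: 11 4-(benzyloxy)-3-methoxy-6-(tosyloxy)-2-(trimethylsilyl)phenyl trifluoromethanesulfonate (1.0 equiv); 14 methyl (Z)-3-hydroxy-2-(2,4,5-trimethoxyphenyl)acrylate (1.5 equiv)
Product: 16 7-(benzyloxy)-8-methoxy-4-oxo-3-(2,4,5-trimethoxyphenyl)chromen-5-yl 4-methylbenzenesulfonate, via aryne 15 (not isolated)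
Conditions: CsF, THF, 65 °C
Reagents that add atoms: none
Why: Proposed new method: fluoride removes the silyl group and the neighbouring triflate departs to give aryne 15, the enolate oxygen of 14 adds to C8a, and the C4a aryl anion so formed attacks the cis-placed ester carbonyl and expels methoxide, so that the O1–C8a and C4–C4a bonds and the pyranone arise in one pot. The closest known reaction type is the fluoride-triggered aryne annulation of salicylate esters to xanthones (O-arylation, then acyl capture); new here is a formyl-ester enol as the oxygen nucleophile, reasonable because its Z form holds oxygen and ester on the same side of C2=C3 just as a salicylate holds phenol and ester. Ring C should close by 6-exo-trig attack of the C4a carbanion on the ester carbon, and no stereocentre is formed. The oxygen must enter at C8a, which is expected because the 5-sulfonyloxy group is a stronger sigma acceptor and bulkier than the 8-methoxy group, so the aryne should accept the nucleophile at the remote carbon and carry the charge at C4a next to the sulfonate. O-arylation rather than C-arylation is favoured by the fully substituted enolate carbon shielded by the ortho-methoxyaryl group, and acyl capture through a six-membered transition state should outrun protonation or loss of tosylate from the C4a anion, tosylate being a much poorer nucleofuge than triflate. The enol proton ends up on the expelled methoxide, so the product should not meet strong base.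

Step 10
Reactants: 16 7-(benzyloxy)-8-methoxy-4-oxo-3-(2,4,5-trimethoxyphenyl)chromen-5-yl 4-methylbenzenesulfonate
Product: 17 7-hydroxy-8-methoxy-4-oxo-3-(2,4,5-trimethoxyphenyl)chromen-5-yl 4-methylbenzenesulfonate
Conditions: H2 (1 atm), 10% Pd/C, EtOAc/THF, rt
Reagents that add atoms: none
Why: Catalytic hydrogenolysis of the aryl benzyl ether should be faster than reduction of the chromone C2=C3 bond and leaves the aryl sulfonate and the methyl ethers untouched.

Step 11
Reactants: 17 7-hydroxy-8-methoxy-4-oxo-3-(2,4,5-trimethoxyphenyl)chromen-5-yl 4-methylbenzenesulfonate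
Product: 18 5,7-dihydroxy-8-methoxy-3-(2,4,5-trimethoxyphenyl)chromen-4-one (isocaviunin)
Conditions: LiOH, THF/H2O, 50 °C; then 1 M HCl
Reagents that add atoms: none
Why: Alkaline hydrolysis of the aryl sulfonate by hydroxide attack at sulfur gives the sulfonate salt without an alkylating by-product, while the substrate reacts as its 7-phenoxide, a vinylogous carboxylate that should protect C2 of the pyranone from ring opening.

Step 12
Reactants: 18 5,7-dihydroxy-8-methoxy-3-(2,4,5-trimethoxyphenyl)chromen-4-one
Product: 19 5-hydroxy-8-methoxy-7-[(2-methylbut-3-en-2-yl)oxy]-3-(2,4,5-trimethoxyphenyl)chromen-4-one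
Conditions: Pd(PPh3)4 (5 mol %), tert-butyl 2-methylbut-3-en-2-yl carbonate, THF, 0 °C to rt
Reagents that add atoms: tert-butyl 2-methylbut-3-en-2-yl carbonate, C=CC(C)(C)OC(=O)OC(C)(C)C
Why: In this Tsuji–Trost O-allylation zerovalent palladium ionises the tertiary carbonate and the acidic, non-chelated 7-phenoxide should attack the more substituted allyl terminus under kinetic control, while the hydrogen-bonded 5-OH stays free.

Step 13
Reactants: 19 5-hydroxy-8-methoxy-7-[(2-methylbut-3-en-2-yl)oxy]-3-(2,4,5-trimethoxyphenyl)chromen-4-one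
Product: 20 5,7-dihydroxy-8-methoxy-6-(3-methylbut-2-en-1-yl)-3-(2,4,5-trimethoxyphenyl)chromen-4-one (6-prenylisocaviunin)
Conditions: o-xylene, 130 °C
Reagents that add atoms: none
Why: Aromatic Claisen rearrangement ([3,3] shift) of the 1,1-dimethylallyl ether should deliver a prenyl group to C6, the only ortho carbon that can re-aromatise because C8 carries the methoxy group.

Compound list
1 | 3-(benzyloxy)-4-methoxybenzaldehyde | COc1ccc(C=O)cc1OCc1ccccc1 | starting material
2 | 3-(benzyloxy)-4-methoxyphenyl formate | COc1ccc(OC=O)cc1OCc1ccccc1 | intermediate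
3 | 3-(benzyloxy)-4-methoxyphenol | COc1ccc(O)cc1OCc1ccccc1 | intermediate
4 | 4-(benzyloxy)-2-hydroxy-5-methoxybenzaldehyde | COc1cc(C=O)c(O)cc1OCc1ccccc1 | intermediate
5 | 5-(benzyloxy)-2-formyl-4-methoxyphenyl 4-methylbenzenesulfonate | COc1cc(C=O)c(OS(=O)(=O)c2ccc(C)cc2)cc1OCc1ccccc1 | intermediate
6 | 5-(benzyloxy)-2-(formyloxy)-4-methoxyphenyl 4-methylbenzenesulfonate | COc1cc(OC=O)c(OS(=O)(=O)c2ccc(C)cc2)cc1OCc1ccccc1 | intermediate
7 | 5-(benzyloxy)-2-hydroxy-4-methoxyphenyl 4-methylbenzenesulfonate | COc1cc(O)c(OS(=O)(=O)c2ccc(C)cc2)cc1OCc1ccccc1 | intermediate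
8 | 5-(benzyloxy)-3-bromo-2-hydroxy-4-methoxyphenyl 4-methylbenzenesulfonate | COc1c(Br)c(O)c(OS(=O)(=O)c2ccc(C)cc2)cc1OCc1ccccc1 | intermediate
9 | 5-(benzyloxy)-3-bromo-4-methoxy-2-[(trimethylsilyl)oxy]phenyl 4-methylbenzenesulfonate | COc1c(Br)c(O[Si](C)(C)C)c(OS(=O)(=O)c2ccc(C)cc2)cc1OCc1ccccc1 | intermediate
10 | lithium 4-(benzyloxy)-3-methoxy-6-(tosyloxy)-2-(trimethylsilyl)phenolate | COc1c([Si](C)(C)C)c([O-])c(OS(=O)(=O)c2ccc(C)cc2)cc1OCc1ccccc1.[Li+] | intermediate
11 | 4-(benzyloxy)-3-methoxy-6-(tosyloxy)-2-(trimethylsilyl)phenyl trifluoromethanesulfonate | COc1c(OCc2ccccc2)cc(OS(=O)(=O)c2ccc(C)cc2)c(OS(=O)(=O)C(F)(F)F)c1[Si](C)(C)C | intermediate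
12 | 2-(2,4,5-trimethoxyphenyl)acetic acid | COc1cc(OC)c(CC(=O)O)cc1OC | starting material
13 | methyl 2-(2,4,5-trimethoxyphenyl)acetate | COC(=O)Cc1cc(OC)c(OC)cc1OC | intermediate
14 | methyl (Z)-3-hydroxy-2-(2,4,5-trimethoxyphenyl)acrylate | COC(=O)/C(=C\O)c1cc(OC)c(OC)cc1OC | intermediate
15 | 4-(benzyloxy)-3-methoxy-6-(tosyloxy)-1,2-didehydrobenzene (aryne) | COC1=C(OCc2ccccc2)C=C(OS(=O)(=O)c2ccc(C)cc2)C#C1 | intermediate
16 | 7-(benzyloxy)-8-methoxy-4-oxo-3-(2,4,5-trimethoxyphenyl)chromen-5-yl 4-methylbenzenesulfonate | COc1cc(OC)c(-c2coc3c(OC)c(OCc4ccccc4)cc(OS(=O)(=O)c4ccc(C)cc4)c3c2=O)cc1OC | intermediate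
17 | 7-hydroxy-8-methoxy-4-oxo-3-(2,4,5-trimethoxyphenyl)chromen-5-yl 4-methylbenzenesulfonate | COc1cc(OC)c(-c2coc3c(OC)c(O)cc(OS(=O)(=O)c4ccc(C)cc4)c3c2=O)cc1OC | intermediate
18 | 5,7-dihydroxy-8-methoxy-3-(2,4,5-trimethoxyphenyl)chromen-4-one (isocaviunin) | COc1cc(OC)c(-c2coc3c(OC)c(O)cc(O)c3c2=O)cc1OC | intermediate
19 | 5-hydroxy-8-methoxy-7-[(2-methylbut-3-en-2-yl)oxy]-3-(2,4,5-trimethoxyphenyl)chromen-4-one | COc1cc(OC)c(-c2coc3c(OC)c(OC(C)(C)C=C)cc(O)c3c2=O)cc1OC | intermediate
20 | 5,7-dihydroxy-8-methoxy-6-(3-methylbut-2-en-1-yl)-3-(2,4,5-trimethoxyphenyl)chromen-4-one (6-prenylisocaviunin) | COc1cc(OC)c(-c2coc3c(OC)c(O)c(CC=C(C)C)c(O)c3c2=O)cc1OC | target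

Total step count: 13 steps.
Longest linear sequence: 11 steps (steps 1–6, then 9–13); steps 7 and 8 form the short branch.

Steps most likely to fail

Step 9. The enolate oxygen may add to the wrong aryne terminus (C4a), the enolate may react through carbon, or the C4a anion may be protonated or lose tosylate before it reaches the ester. The fallback avoids the aryne altogether and uses classical isoflavone chemistry; it sets out from acid 12 and comes back to the route at 18. Acid 12 and commercial phloroglucinol are condensed with BF3·OEt2 at 90 °C (Friedel–Crafts acylation) to 1-(2,4,6-trihydroxyphenyl)-2-(2,4,5-trimethoxyphenyl)ethanone F1. One-carbon closure with DMF, BF3·OEt2 and MsCl at 70 °C should give 5,7-dihydroxy-3-(2,4,5-trimethoxyphenyl)chromen-4-one F2. BnBr (1 equiv) and K2CO3 in acetone benzylate only the non-chelated 7-OH to give 7-(benzyloxy)-5-hydroxy-3-(2,4,5-trimethoxyphenyl)chromen-4-one F3. Elbs persulfate oxidation (K2S2O8, aqueous KOH/pyridine, rt; then dilute HCl, 80 °C) hydroxylates C8, the position para to the 5-phenoxide, to give 7-(benzyloxy)-5,8-dihydroxy-3-(2,4,5-trimethoxyphenyl)chromen-4-one F4. MeI (1 equiv) and K2CO3 in acetone methylate the non-chelated 8-OH to give 7-(benzyloxy)-5-hydroxy-8-methoxy-3-(2,4,5-trimethoxyphenyl)chromen-4-one F5. Hydrogenolysis (H2, 10% Pd/C, EtOAc) then gives 18, and steps 12 and 13 follow unchanged.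

Step 6. n-BuLi may attack the sulfonate sulfur and strip the tosyl group in competition with bromine–lithium exchange. The fallback keeps every sulfonate out of the lithiation; it sets out from 8 and comes back at 11. LiOH in THF/H2O removes the tosyl group to give 5-(benzyloxy)-3-bromo-4-methoxybenzene-1,2-diol F6, handled under argon. HMDS converts it into [5-(benzyloxy)-3-bromo-4-methoxy-1,2-phenylene]bis(oxy)bis(trimethylsilane) F7. n-BuLi at −78 °C then effects exchange and retro-Brook shift, and aqueous work-up should give 5-(benzyloxy)-4-methoxy-3-(trimethylsilyl)benzene-1,2-diol F8. TsCl (1 equiv) with Et3N at −20 °C should sulfonylate the hydroxyl remote from the bulky silyl group, giving 5-(benzyloxy)-2-hydroxy-4-methoxy-3-(trimethylsilyl)phenyl 4-methylbenzenesulfonate F9. Tf2O and pyridine in CH2Cl2 at 0 °C convert the hindered phenol into 11.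

Step 12. The tertiary ether may be re-ionised by zerovalent palladium and drift to the linear prenyl ether, or the allyl unit may be lost. The fallback builds the same ether through an alkyne; it sets out from 18 and comes back at 19. Propargylation with methyl 2-methylbut-3-yn-2-yl carbonate (CuCl2·2H2O cat., DBU, MeCN, 0 °C) should give 5-hydroxy-8-methoxy-7-[(2-methylbut-3-yn-2-yl)oxy]-3-(2,4,5-trimethoxyphenyl)chromen-4-one F10. Semihydrogenation (H2, Pd/CaCO3 poisoned with Pb(OAc)2, quinoline, EtOAc, rt) then gives 19.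

Further compounds
F1 | step 9 | 1-(2,4,6-trihydroxyphenyl)-2-(2,4,5-trimethoxyphenyl)ethanone | COc1cc(OC)c(CC(=O)c2c(O)cc(O)cc2O)cc1OC
F2 | step 9 | 5,7-dihydroxy-3-(2,4,5-trimethoxyphenyl)chromen-4-one | COc1cc(OC)c(-c2coc3cc(O)cc(O)c3c2=O)cc1OC
F3 | step 9 | 7-(benzyloxy)-5-hydroxy-3-(2,4,5-trimethoxyphenyl)chromen-4-one | COc1cc(OC)c(-c2coc3cc(OCc4ccccc4)cc(O)c3c2=O)cc1OC
F4 | step 9 | 7-(benzyloxy)-5,8-dihydroxy-3-(2,4,5-trimethoxyphenyl)chromen-4-one | COc1cc(OC)c(-c2coc3c(O)c(OCc4ccccc4)cc(O)c3c2=O)cc1OC
F5 | step 9 | 7-(benzyloxy)-5-hydroxy-8-methoxy-3-(2,4,5-trimethoxyphenyl)chromen-4-one | COc1cc(OC)c(-c2coc3c(OC)c(OCc4ccccc4)cc(O)c3c2=O)cc1OC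
F6 | step 6 | 5-(benzyloxy)-3-bromo-4-methoxybenzene-1,2-diol | COc1c(Br)c(O)c(O)cc1OCc1ccccc1
F7 | step 6 | [5-(benzyloxy)-3-bromo-4-methoxy-1,2-phenylene]bis(oxy)bis(trimethylsilane) | COc1c(Br)c(O[Si](C)(C)C)c(O[Si](C)(C)C)cc1OCc1ccccc1
F8 | step 6 | 5-(benzyloxy)-4-methoxy-3-(trimethylsilyl)benzene-1,2-diol | COc1c([Si](C)(C)C)c(O)c(O)cc1OCc1ccccc1
F9 | step 6 | 5-(benzyloxy)-2-hydroxy-4-methoxy-3-(trimethylsilyl)phenyl 4-methylbenzenesulfonate | COc1c([Si](C)(C)C)c(O)c(OS(=O)(=O)c2ccc(C)cc2)cc1OCc1ccccc1
F10 | step 12 | 5-hydroxy-8-methoxy-7-[(2-methylbut-3-yn-2-yl)oxy]-3-(2,4,5-trimethoxyphenyl)chromen-4-one | COc1cc(OC)c(-c2coc3c(OC)c(OC(C)(C)C#C)cc(O)c3c2=O)cc1OC
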